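Whatever reagent a flask holds, if it acts in both steps it cancels when I divide the rate at which product forms by the rate at which starting material goes on, and time goes with it. Let c be the fraction of the charge found as intermediate B plus product. While c is small, what remains is one constant: the split number, twice product over c squared, a selectivity factor.

| flask | starting material | reagent | protic impurity | remark | time |
|---|---|---|---|---|---|
| Thursday's | 10 mM (fed, over 2.0 min) | 13 mM | 0.50 mM | the very flask that is asked about, followed so far; the fed solution adds 0.50 times the starting volume |  |
| Saturday's | 20 mM (fed, over 2.0 min) | 13 mM | 0.50 mM | run made earlier; the fed solution adds 0.50 times the starting volume |  |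
| flask | 10 mM (fed, over 2.0 min) | 13.0 mM | 0.500 mM | the fed solution adds 0.50 times the starting volume | 40 min |

| run | time / min | product / % | intermediate B / % |
|---|---|---|---|
| Thursday's | 1.33 | 0.1 | 0.6 |
| Thursday's | 4.00 | 0 | 1.5 |
| Thursday's | 8.00 | 0.4 | 6.1 |
| Thursday's | 12.0 | 1.3 | 9.8 |
| Thursday's | 15.0 | 2.3 | 12.2 |
| Saturday's | 2.50 | 0 | 0.4 |
| Saturday's | 8.00 | 0.6 | 6.4 |
| Saturday's | 12.0 | 1.5 | 9.0 |
| Saturday's | 20.0 | 4.4 | 14.2 |
| Saturday's | 30.0 | 7.4 | 17.8 |

(scatter of a reading: 0.5 percentage points)

- how much product the flask holds at 40 min, in percent of the starting material charged
- how much intermediate B the flask holds at 40 min, in percent of the starting material charged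

- every charge counts on the volume at the start, and the solution that is fed holds the whole dose
- percentages count the whole charge, also what has not yet gone in

What must I know well? Not the charges: this flask is Thursday's run continued, so reagent, impurity and feed are already inside its readings. Product follows the split number directly but c squared, so an error in c counts twice. So c comes first.

I assume Saturday's late pace suits this flask's falling reagent: the logarithm of what remains unconverted, between 8.00 min and 30.0 min, drops 0.00990 /min. From Thursday's 14.5% at 15.0 min, that gives c = 0.332 at 40 min. Saturday's last reading puts the split number at 2.33, and Thursday's last reads 2.19. My reckoning: product 0.129, intermediate B 0.203.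

The forecast, reasoning from “Doubling the charge leaves the early percent-per-minute rate unchanged” and a first-order step to product, says product 13.3% and intermediate B 21.0%.

The flask gives product 15.2% and intermediate B 19.3%, so the forecast stands within its margins. Removing the reaction of starting material with protic impurity barely changes product. On the flask's own c of 34.5%, the split number gives product 0.139.

    starting material + reagent → intermediate A (k = 0.0290 /M/s)
    reagent + intermediate B → product (k = 0.0789 /M/s)
    intermediate A → intermediate B (k = 0.00681 /s)
    starting material + protic impurity → quenched substrate (k = 0.306 /M/s)

For the neighbour flask with 5.2 mM of reagent, all else as in this flask, I scale the logarithm by the reagent ratio, so c = 0.149, product 0.0260 and intermediate B 0.123. That neighbour flask gives product 3.33% and intermediate B 12.4%.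

The readings were computed with constants of no real substance.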